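At 10 min after mixing, I want the target standing in each flask at 5 °C, and the earlier runs suggest that the reading time may matter less than where each flask stops.

| flask | substrate | partner | catalyst | temperature | remark | time |
|---|---|---|---|---|---|---|
| south-west | 0.10 M | 0.071 M | 20 mM | 0 °C | run made earlier |  |
| east | 0.10 M | 0.47 M | 20 mM | 11 °C | run made earlier |  |
| theta | 0.10 M | 0.200 M | 20 mM | 5 °C |  | 10 min |
| epsilon | 0.10 M | 0.300 M | 20 mM | 5 °C |  | 10 min |
| beta | 0.10 M | 0.400 M | 20 mM | 5 °C |  | 10 min |
| gamma | 0.10 M | 0.0500 M | 20 mM | 5 °C |  | 10 min |
| zeta | 0.10 M | 0.105 M | 20 mM | 5 °C |  | 10 min |

- south-west (time / min: target / %): 0.417: 5; 0.667: 7; 1.00: 7; 1.33: 11; 2.00: 14; 3.00: 15; 5.00: 19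
- east (time / min: target / %): 0.250: 30; 0.833: 57; 1.33: 63; 2.00: 68; 3.00: 67; 4.00: 69; 5.00: 70

(standard deviation of a reading: 1.5 percentage points)

- the analysis behind the earlier runs scatters by 1.5 percentage points, standard deviation

- the flasks put in order of amount of target, in percent of the substrate charged, best first, at 10 min (theta / epsilon / beta / gamma / zeta)
- the amount of target, in percent of the substrate charged of the flask you put first, at 10 min
- the amount of target, in percent of the substrate charged of the flask you put last, at 10 min

Both earlier runs slow down with partner to spare: at its last reading the south-west run still holds 0.0520 M of partner, and the east run 0.400 M. So I read the reaction as reversible and look for one number, the stopping quotient: c(target) divided by the product of c(substrate) and c(partner) in a flask that has stopped, which is the equilibrium constant. Each run gives its own value of this number, from a very different partner charge and at its own temperature.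

Taken at the last readings, the two ways part: the east run gives 5.83 M⁻¹, and the south-west run gives 4.51 M⁻¹, so the east value is larger. I suspect the east reading first: its last value of 70% is the highest of the final four, and on that flat stretch one reading can be scatter. The mean of those four, 68.5%, gives 5.42 M⁻¹, which lies closer to the south-west value. The remaining gap may belong to temperature or to the scatter of the readings, and 5 °C lies between the two run temperatures, so I take the midpoint as my stopping quotient, 4.96 M⁻¹.

The reading time is twice the last south-west time, so I treat the flasks as stopped when they are read. Solving the quotient as a quadratic in the target formed, I get 62.6% for beta and 14.9% for gamma.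

The forecast, made from the same runs, gives the order beta > epsilon > theta > zeta > gamma, with beta at 65% (range 58% to 72%) and gamma at 16% (range 12% to 19%). Its ground is “The simplest reading is a reversible reaction”. My two values are lower than its own, but they lie inside its ranges.

The flasks give beta > epsilon > theta > zeta > gamma, with beta at 62.3% and gamma at 14.7%.

    substrate + partner + catalyst ⇌ target + catalyst, rate k1*[substrate]*[partner]*[catalyst] forward; the back reaction follows from the equilibrium constant (K = 4.90 M⁻¹, k = 2.10 M⁻² s⁻¹, Ea = 46.0 kJ mol⁻¹, ΔH = 6.00 kJ mol⁻¹)
    (constants at 5 °C)

My quotient of 4.96 M⁻¹ had given 62.6% and 14.9% for these two flasks. Now I take the neighbour of gamma, charged with 0.085 M of partner and otherwise unchanged. The same quadratic with the same quotient gives 23.4%. At 10.0 min that neighbour holds target equal to 23.2% of the substrate charged, with 77% of its substrate and 73% of its own partner charge still there.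

The runs were generated by integration on assumed constants; scatter was added.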